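Everything rests on reading the C19 carboxyl carbon on quaternary C4 as a former ring atom. Ring A (C1–C5, C10) is cut at C3–C4 back to a seven-membered α-chloro ketone, C10–C1–C2–C3–C19(=O)–C4(Cl)(CH3)–C5. One stereospecific Favorskii contraction forms C3–C4, pushes C19 out of the ring as the axial ester and sets the C4 stereocentre. It exploits the C3H2–C4(CH3)(CO2H) array of ring A. The trans-fused 6–7 precursor comes from (R)-carvone, which delivers ring B, C5, C4 and both C4/C8 methyl groups, by two α′-alkylations and ring-closing metathesis. The enone then gives the C8=C9 enol triflate for a B-alkyl Suzuki coupling with the side chain.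

Key step: step 7

Remark: all atoms carry the labdane numbers of the target (ring A C1–C5/C10, ring B C5–C10, C17 = 8-CH3, C18 = 4-CH3, C19 = carboxyl carbon, C20 = 10-CH3). β is the face of C20 and α the opposite face.

Step 1
Reactants: 1 (R)-(−)-carvone
Product: 3 6-methylcarvone (both C10 epimers), via lithium dienolate 2 (not isolated)
Conditions: LDA, THF, −78 °C; MeI, −78 → 0 °C
Reagents that add atoms: iodomethane, CI; lithium diisopropylamide (lithium of 2 only), CC(C)N([Li])C(C)C
Why: Kinetic α′-deprotonation of the enone at C10 followed by SN2 methylation (enolate alkylation) installs C20; the configuration of the new centre is irrelevant because it is planarised again in step 2.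

Step 2
Reactants: 3 6-methylcarvone; 4 5-iodopent-1-ene
Product: 6 6-methyl-6-(pent-4-enyl)carvone (pentenyl α; C20 β), via lithium dienolate 5 (not isolated)
Conditions: LDA, THF/DMPU, −78 °C; 4, −78 °C → rt
Reagents that add atoms: lithium diisopropylamide (lithium of 5 only), CC(C)N([Li])C(C)C
Why: Enolate alkylation of the tetrasubstituted cross-conjugated dienolate builds quaternary C10, and the electrophile should enter anti to the neighbouring pseudo-axial C5 isopropenyl group, so the C1 chain ends up α (trans to isopropenyl) and C20 β.

Step 3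
Reactants: 6 6-methyl-6-(pent-4-enyl)carvone
Product: 7 trans-fused 6–7 dienone (C4=C19 olefin)
Conditions: Grubbs II (5 mol %), CH2Cl2 (high dilution), reflux
Reagents that add atoms: none
Why: Ring-closing olefin metathesis between the terminal olefin and the 1,1-disubstituted isopropenyl group, which can both sit equatorial on ring B, closes the seven-membered ring as its trisubstituted olefin with loss of ethene, while the electron-poor enone olefin stays inert and no stereocentre is formed.

Step 4
Reactants: 7 trans-fused 6–7 dienone
Product: 8 4α,19α-epoxide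
Conditions: mCPBA, CH2Cl2, 0 °C
Reagents that add atoms: 3-chloroperbenzoic acid, OOC(=O)c1cccc(Cl)c1
Why: Prilezhaev epoxidation is chemoselective for the electron-rich trisubstituted olefin over the enone and should take place on the convex α face, anti to the axial C20 methyl group that is gauche to C4, which sets C4 and C19.

Step 5
Reactants: 8 4α,19α-epoxide
Product: 9 4β-chloro-19α-hydroxy chlorohydrin
Conditions: HCl (1 M in Et2O), CH2Cl2, −40 °C
Reagents that add atoms: hydrogen chloride, Cl
Why: Acid-mediated epoxide opening (hydrochlorination) should occur at the tertiary, cation-stabilising C4 with inversion in a trans-diaxial-type anti opening, which places chlorine on the β face and C18 on the α face and leaves the 19α-C–O bond untouched.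

Step 6
Reactants: 9 4β-chloro-19α-hydroxy chlorohydrin
Product: 10 4β-chloro-4α-methyl-19-ketone
Conditions: Dess–Martin periodinane, CH2Cl2, 0 °C → rt
Reagents that add atoms: none
Why: Dess–Martin oxidation converts the secondary alcohol into the ketone under non-basic conditions, so the chlorohydrin cannot re-close to the epoxide and C4, which bears no hydrogen, cannot epimerise.

Step 7
Reactants: 10 4β-chloro-4α-methyl-19-ketone
Product: 12 ring-contracted enone 2-(trimethylsilyl)ethyl ester, via cyclopropanone 11 (not isolated)
Conditions: Me3SiCH2CH2OH, n-BuLi, Et2O, 0 °C; then 10, 0 °C → rt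
Reagents that add atoms: 2-(trimethylsilyl)ethanol (used as its lithium alkoxide), OCC[Si](C)(C)C
Why: The alkoxide enolises the C19 ketone at C3, its only hydrogen-bearing α-carbon, and the enolate expels the tertiary C4 chloride to give cyclopropanone 11; alkoxide then adds to the strained C19 carbonyl and the hemiketal anion breaks the C19–C3 bond, the one that releases the less substituted (secondary) carbanion, which is protonated to C3H2 while C19 stays on C4 as the ester. The closest known reaction type is the Favorskii ring contraction of 2-chloro-2-methylcycloalkanones to 1-methylcycloalkanecarboxylates. The C3–C4 bond forms by a transannular 3-exo-tet displacement inside the seven-membered ring, which closes the cyclopropanone and the six-membered ring A (C1–C5, C10) in the same event. C4 is the only new stereocentre and is controlled by the C–Cl configuration of 10: in a weakly ionising ethereal medium the closure proceeds with inversion, so 4β-Cl/4α-CH3 becomes 4β (axial) ester/4α-CH3. The step needs the 1,3-displacement to outrun E2 loss of HCl toward H-5, ionisation to a planar oxyallyl species and epoxy-ether formation by attack at C19; fast reversible enolisation at C3, the pseudo-axial C–Cl bond lying parallel to the enolate π system and the non-polar solvent should secure this. The ring-B enone is a spectator because C10 is quaternary and its γ-deprotonation is reversible.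

Step 8
Reactants: 12 ring-contracted enone 2-(trimethylsilyl)ethyl ester
Product: 14 C8=C9 enol triflate, via lithium enolate 13 (not isolated)
Conditions: L-Selectride, THF, −78 °C; PhNTf2, −78 °C → rt
Reagents that add atoms: N-phenylbis(trifluoromethanesulfonimide), O=S(=O)(N(c1ccccc1)S(=O)(=O)C(F)(F)F)C(F)(F)F; L-Selectride (lithium of 13 only), [Li+].CCC(C)[BH-](C(C)CC)C(C)CC
Why: Conjugate hydride reduction of the enone, whose carbonyl is shielded by quaternary C10, gives the C8=C9 enolate regiospecifically and O-sulfonylation traps it as the tetrasubstituted enol triflate, with no stereocentre created and the hindered C19 ester untouched.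

Step 9
Reactants: 15 (E)-3-methylpent-2-en-4-yn-1-ol
Product: 16 (E)-3-methylpenta-2,4-dien-1-ol
Conditions: H2 (1 atm), Lindlar catalyst, quinoline, EtOAc, rt
Reagents that add atoms: none
Why: Lindlar semihydrogenation reduces the terminal alkyne to the vinyl group and leaves the E-trisubstituted olefin (the later C13=C14) unchanged.

Step 10
Reactants: 16 (E)-3-methylpenta-2,4-dien-1-ol
Product: 17 (E)-dienyl TBS ether
Conditions: TBSCl, imidazole, CH2Cl2, rt
Reagents that add atoms: tert-butyldimethylsilyl chloride, CC(C)(C)[Si](C)(C)Cl
Why: Standard silylation masks the primary allylic alcohol against the borane and the basic coupling medium.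

Step 11
Reactants: 17 (E)-dienyl TBS ether; 14 C8=C9 enol triflate
Product: 19 doubly silyl-protected labdadiene, via B-alkyl-9-BBN borane 18 (not isolated)
Conditions: 17, 9-BBN, THF, 0 °C → rt; then 14, PdCl2(dppf) (10 mol %), AsPh3, Cs2CO3, DMF/H2O, 50 °C
Reagents that add atoms: 9-borabicyclo[3.3.1]nonane (boryl group of 18 only), [H]B1C2CCCC1CCC2
Why: Anti-Markovnikov hydroboration of the monosubstituted vinyl terminus (the trisubstituted olefin reacts much more slowly with 9-BBN) and B-alkyl Suzuki–Miyaura coupling with the enol triflate form the C9–C11 bond with retention of both olefin positions and of the E geometry.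

Step 12
Reactants: 19 doubly silyl-protected labdadiene
Product: 20 15-hydroxylabda-8(9),13E-dien-19-oic acid
Conditions: TBAF, THF, rt; aq. NH4Cl
Reagents that add atoms: none
Why: Fluoride-induced desilylation cleaves the silyl ether and, through β-fragmentation of the 2-silylethyl group to ethene, the ester; both attacks occur at silicon, so the steric shielding of the axial C19 carbonyl does not matter.

Step 13
Reactants: 20 15-hydroxylabda-8(9),13E-dien-19-oic acid
Product: 21 15-acetoxylabda-8(9),13E-dien-19-oic acid (target)
Conditions: Ac2O, pyridine, DMAP (cat.), CH2Cl2, 0 °C → rt; aq. work-up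
Reagents that add atoms: acetic anhydride, CC(=O)OC(C)=O
Why: O-Acylation of the primary allylic alcohol gives the acetate, and any mixed anhydride formed at the hindered acid is hydrolysed at its acetyl carbonyl during aqueous work-up.

Compound list
1 | (R)-(−)-carvone, (5R)-2-methyl-5-(prop-1-en-2-yl)cyclohex-2-en-1-one | O=C1C(C)=CC[C@@H](C(C)=C)C1 | starting material
2 | lithium cross-conjugated dienolate of 1 (C9–OLi, C9=C10, C7=C8) | [Li]OC1=C[C@H](C(C)=C)CC=C1C | intermediate
3 | 6-methylcarvone, (5R)-2,6-dimethyl-5-(prop-1-en-2-yl)cyclohex-2-en-1-one, both epimers at C10 | O=C1C(C)=CC[C@@H](C(C)=C)C1C | intermediate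
4 | 5-iodopent-1-ene | C=CCCCI | starting material
5 | lithium dienolate of 3 (tetrasubstituted C9=C10) | [Li]OC1=C(C)[C@H](C(C)=C)CC=C1C | intermediate
6 | (5S,6S)-2,6-dimethyl-6-(pent-4-en-1-yl)-5-(prop-1-en-2-yl)cyclohex-2-en-1-one (pentenyl α, trans to isopropenyl; C20 β) | O=C1C(C)=CC[C@@H](C(C)=C)[C@]1(C)CCCC=C | intermediate
7 | trans-fused 6–7 dienone, (4aS,9aS)-2,5,9a-trimethyl-4,4a,7,8,9,9a-hexahydro-1H-benzo[7]annulen-1-one (seven-membered ring C10–C1–C2–C3–C19H=C4(CH3)–C5; 5α-H, 10β-CH3) | O=C1C(C)=CC[C@H]2C(C)=CCCC[C@]12C | intermediate
8 | 4α,19α-epoxide of 7 | O=C1C(C)=CC[C@H]2[C@]3(C)O[C@@H]3CCC[C@]12C | intermediate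
9 | chlorohydrin: 4β-chloro-4α-methyl-19α-hydroxy derivative of the 6–7 enone | O=C1C(C)=CC[C@H]2[C@@](C)(Cl)[C@H](O)CCC[C@]12C | intermediate
10 | α-chloro ketone: 4β-chloro-4α-methyl-19-oxo derivative of the 6–7 enone | O=C1C(C)=CC[C@H]2[C@@](C)(Cl)C(=O)CCC[C@]12C | intermediate
11 | cyclopropanone: C19=O bridging C3 and C4 on the β face of the new ring A | O=C1C(C)=CC[C@H]2[C@@]3(C)C(=O)[C@H]3CC[C@]12C | intermediate
12 | trans-octalone ester: C9=O, C7=C8, 8-CH3, 10β-CH3, 5α-H, 4α-CH3, 4β-CO2CH2CH2SiMe3 | O=C1C(C)=CC[C@H]2[C@@](C)(C(=O)OCC[Si](C)(C)C)CCC[C@]12C | intermediate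
13 | lithium C8=C9 enolate obtained from 12 by 1,4-reduction | [Li]OC1=C(C)CC[C@H]2[C@@](C)(C(=O)OCC[Si](C)(C)C)CCC[C@]12C | intermediate
14 | C8=C9 enol triflate (C9–OTf) of the decalin ester | O=S(=O)(OC1=C(C)CC[C@H]2[C@@](C)(C(=O)OCC[Si](C)(C)C)CCC[C@]12C)C(F)(F)F | intermediate
15 | (E)-3-methylpent-2-en-4-yn-1-ol | OC/C=C(\C)C#C | starting material
16 | (E)-3-methylpenta-2,4-dien-1-ol | OC/C=C(\C)C=C | intermediate
17 | tert-butyldimethylsilyl ether of 16 | CC(C)(C)[Si](C)(C)OC/C=C(\C)C=C | intermediate
18 | B-[(E)-5-(tert-butyldimethylsilyloxy)-3-methylpent-3-enyl]-9-BBN | CC(C)(C)[Si](C)(C)OC/C=C(\C)CCB1C2CCCC1CCC2 | intermediate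
19 | 2-(trimethylsilyl)ethyl 15-(tert-butyldimethylsilyloxy)labda-8(9),13E-dien-19-oate | CC(C)(C)[Si](C)(C)OC/C=C(\C)CCC1=C(C)CC[C@H]2[C@@](C)(C(=O)OCC[Si](C)(C)C)CCC[C@]12C | intermediate
20 | 15-hydroxylabda-8(9),13E-dien-19-oic acid | OC/C=C(\C)CCC1=C(C)CC[C@H]2[C@@](C)(C(=O)O)CCC[C@]12C | intermediate
21 | 15-acetoxylabda-8(9),13E-dien-19-oic acid (CNP0326733.1) | CC(=O)OC/C=C(\C)CCC1=C(C)CC[C@H]2[C@@](C)(C(=O)O)CCC[C@]12C | target

Total step count: 13. Longest linear sequence: 11 (steps 1–8 and 11–13).

Steps most likely to fail

Step 7 (Favorskii contraction). The base may induce loss of HCl toward C5. Alternatively the enolate may ionise to a planar oxyallyl species, which would erase the stereochemical information at C4. The fallback replaces the anionic contraction by a cationic one; it sets out from 7 and returns at 12.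
- NBS in aqueous DME should deliver bromine from the α face and water to the tertiary C4 from the β face, giving the bromohydrin F1.
- K2CO3 in MeOH closes this to the 4β,19β-epoxide F2.
- Methylaluminium bis(4-bromo-2,6-di-tert-butylphenoxide) at −78 °C ionises the C4–O bond, and C3 migrates from C19 to C4 anti to the departing oxygen (semipinacol, Meinwald-type ring contraction). This gives the 4β-formyl-4α-methyl octalone F3.
- Pinnick oxidation gives the enone acid F4.
- Mitsunobu esterification with 2-(trimethylsilyl)ethanol gives 12.

Step 5 (epoxide to tertiary chloride). The protonated epoxide may collapse by 1,2-hydride shift or proton loss before chloride is captured. Chloride capture on the hindered β face may also proceed with incomplete inversion. The fallback moves the halogen to C3; it sets out from 8 and returns at 12.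
- BF3·OEt2 in CH2Cl2 at −78 °C makes the hydride shift the productive path and gives the 4-methyl-19-ketone F5.
- Kinetic deprotonation at the less hindered C3 (LDA, −78 °C) and a quench with NBS give the 3-bromo ketone F6.
- Lithium 2-(trimethylsilyl)ethoxide then enolises toward C4, and the Favorskii reaction runs through the same cyclopropanone 11 to 12.
- The C3 bromide epimerises under these conditions, so the C4 configuration rests on closure to the cyclopropanone that keeps C18 away from C20.

Step 11 (B-alkyl Suzuki coupling). Oxidative addition of the tetrasubstituted triflate next to quaternary C10 may be slow, so that protodeboronation or β-hydride elimination of the alkyl partner takes over. The fallback uses carbonyl addition and dehydration; it sets out from 12 and 18 and returns at 19.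
- L-Selectride reduction of 12 with a proton quench gives the saturated 8-methyl-9-ketone F7.
- Borane 18 is converted with I2/NaOMe into the homoallylic iodide F8.
- Iodine–lithium exchange (t-BuLi), transmetalation to cerium (CeCl3) and addition to F7 give the tertiary alcohol F9.
- Dehydration with SOCl2/pyridine toward the more substituted endocyclic position gives 19.

Further compounds
F1 | step 7 | 19α-bromo-4β-hydroxy-4α-methyl bromohydrin of 7 | O=C1C(C)=CC[C@H]2[C@@](C)(O)[C@H](Br)CCC[C@]12C
F2 | step 7 | 4β,19β-epoxide of 7 | O=C1C(C)=CC[C@H]2[C@@]3(C)O[C@H]3CCC[C@]12C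
F3 | step 7 | ring-contracted aldehyde, 4β-formyl-4α-methyl octalone | O=C1C(C)=CC[C@H]2[C@@](C)(C=O)CCC[C@]12C
F4 | step 7 | ring-contracted enone acid, 4β-carboxy-4α-methyl octalone | O=C1C(C)=CC[C@H]2[C@@](C)(C(=O)O)CCC[C@]12C
F5 | step 5 | 4-methyl-19-ketone of the 6–7 enone (C4 epimerisable) | O=C1C(C)=CC[C@H]2C(C)C(=O)CCC[C@]12C
F6 | step 5 | 3-bromo-4-methyl-19-ketone of the 6–7 enone (C3 and C4 epimerisable) | O=C1C(C)=CC[C@H]2C(C)C(=O)C(Br)CC[C@]12C
F7 | step 11 | saturated 8-methyl-9-ketone of the decalin ester (C8 epimers) | O=C1C(C)CC[C@H]2[C@@](C)(C(=O)OCC[Si](C)(C)C)CCC[C@]12C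
F8 | step 11 | (E)-5-iodo-3-methylpent-2-enyl tert-butyldimethylsilyl ether | CC(C)(C)[Si](C)(C)OC/C=C(\C)CCI
F9 | step 11 | C9 tertiary alcohol carrying the side chain (C8 and C9 epimers) | CC(C)(C)[Si](C)(C)OC/C=C(\C)CCC1(O)C(C)CC[C@H]2[C@@](C)(C(=O)OCC[Si](C)(C)C)CCC[C@]12C
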